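**Retrosynthetic overview**
1. Ring A comes intact from safranal 1: allylic bromination (2), then α-prenylation with 3 of the trienolate 4 builds the quaternary carbon of racemic aldehyde 5.
2. One chiral dioxirane epoxidises the prenyl alkene (6) and the ring alkene (7): three C–O stereocentres are set and the enantiomer of 5 with the matched quaternary carbon is selected.
3. Bromide opens both oxiranes (8; the ring oxirane at its allylic carbon, as in the presumed prepacifenol-type precursor) and the freed side-chain alkoxide closes on the aldehyde: tetrahydrofuran ring, lactol 9.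
4. The lactol is ionised and the neighbouring tertiary hydroxyl captures the oxocarbenium ion: oxetane acetal 10; loss of HBr gives the isopropenyl group of target 11.
5. Ring order: cyclohexadiene (bought) → two oxiranes → tetrahydrofuran → oxetane.

Assumption (biogenesis): the target is taken to arise from a prepacifenol-type 10-bromo-7,8-epoxychamigr-9-ene after C4–C5 cleavage to an aldehyde, by bromide opening of the oxirane at C8 and closure of the aldehyde by the C2 and C7 oxygens; steps 4 and 5 copy these events.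

Atom labels in the text (chamigrane type; locants inside names are IUPAC): C1/C2 = CH2 and CH–O of the tetrahydrofuran, C3/C4/C15 = isopropenyl, C5 = acetal CH, C6 = spiro carbon, C7 = C(CH3)–O, C8 = CHBr, C9=C10(Br), C11 = C(CH3)2; target = 2R,5S,6S,7S,8S.

**Step 1**
Reactants: 1 safranal (2,6,6-trimethylcyclohexa-1,3-diene-1-carbaldehyde)
Product: 2 (±)-5-bromo-2,6,6-trimethylcyclohexa-1,3-diene-1-carbaldehyde
Conditions: NBS (1.05 equiv), AIBN (cat.), PhCF3, 80 °C
Reagents that add atoms: N-bromosuccinimide, O=C1CCC(=O)N1Br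
Why: Wohl–Ziegler allylic bromination, in which H-abstraction from the only ring allylic CH2 gives a formyl-conjugated pentadienyl radical that takes bromine at the terminus keeping the dienal conjugated (C10), by analogy with the NBS bromination of β-cyclocitral; the new CHBr centre is racemic and is erased in step 2.

**Step 2**
Reactants: 2 (±)-5-bromo-2,6,6-trimethylcyclohexa-1,3-diene-1-carbaldehyde, 3 prenyl bromide (1-bromo-3-methylbut-2-ene)
Product: 5 (±)-5-bromo-2,6,6-trimethyl-1-(3-methylbut-2-en-1-yl)cyclohexa-2,4-diene-1-carbaldehyde, via potassium trienolate 4 (not isolated)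
Conditions: t-BuOK (1.1 equiv), THF/t-BuOH, −20 °C; then 3, −20 to 0 °C
Reagents that add atoms: prenyl bromide (compound 3), CC(C)=CCBr
Why: Deconjugative α-alkylation of an α,β-unsaturated aldehyde, in which equilibrating t-BuOK removes the acidified H–C(Br) proton to give the linear bromine-terminated trienolate, which like cyclocitral-type extended enolates is C-alkylated at the α-carbon by the reactive allylic bromide (t-BuOH solvation disfavours O-alkylation), creating C6 as a racemate and fixing the 10-bromo-7,9-diene.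

**Step 3**
Reactants: 5 (±)-5-bromo-2,6,6-trimethyl-1-(3-methylbut-2-en-1-yl)cyclohexa-2,4-diene-1-carbaldehyde
Product: 7 (1S,2S,6R)-4-bromo-2-{[(2R)-3,3-dimethyloxiran-2-yl]methyl}-1,3,3-trimethyl-7-oxabicyclo[4.1.0]hept-4-ene-2-carbaldehyde, via side-chain mono-epoxide 6 (not isolated)
Conditions: 1,2:4,5-di-O-isopropylidene-β-D-erythro-2,3-hexodiulo-2,6-pyranose (Shi ketone from D-fructose, 0.6 equiv), Oxone (2KHSO5·KHSO4·K2SO4), K2CO3, Bu4NHSO4, MeCN/DMM/H2O (pH 10.5), −5 to 0 °C; chromatography
Reagents that add atoms: potassium peroxymonosulfate KHSO5 (from Oxone), [K+].[O-]S(=O)(=O)OO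
Why: Shi asymmetric epoxidation, in which the D-fructose-derived dioxirane gives the R oxirane carbon from the R–CH2–CH=C(CH3)2 unit (sets C2) and by the same facial rule epoxidises the electron-richer trisubstituted C7=C8 bond of the bromodiene on the formyl face of the 1R enantiomer of 5 (matched with the smaller CHO group; sets C7 and C8), whereas the 1S enantiomer is mismatched and ends as a separable diastereomer, so C6 is selected here (at most 50 % from the racemate).

**Step 4**
Reactants: 7 (1S,2S,6R)-4-bromo-2-{[(2R)-3,3-dimethyloxiran-2-yl]methyl}-1,3,3-trimethyl-7-oxabicyclo[4.1.0]hept-4-ene-2-carbaldehyde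
Product: 9 (3R,5S,6S,7S)-7,9-dibromo-3-(2-bromopropan-2-yl)-6,10,10-trimethyl-2-oxaspiro[4.5]dec-8-ene-1,6-diol (C1 epimers), via ring-opened bis-bromohydrin aldehyde 8 (not isolated)
Conditions: MgBr2·OEt2 (2.5 equiv), Et2O/CH2Cl2, −40 to −10 °C; aq. NH4Cl
Reagents that add atoms: magnesium bromide diethyl etherate, [Mg+2].[Br-].[Br-].CCOCC
Why: Lewis acid-assisted halohydrin formation, in which bromide opens the vinyl oxirane by SN2 at the allylic C8 (inversion, Br anti to the C7 oxygen, the C8–O cleavage typical of prepacifenol-type epoxides) and the side-chain oxirane at the tertiary C3 (C2–O untouched, C2 stays R), after which the C2 alkoxide adds to the neighbouring aldehyde and closes the tetrahydrofuran as its five-membered lactol, which also shields the magnesium aldolate from retro-aldol cleavage.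

**Step 5**
Reactants: 9 (3R,5S,6S,7S)-7,9-dibromo-3-(2-bromopropan-2-yl)-6,10,10-trimethyl-2-oxaspiro[4.5]dec-8-ene-1,6-diol
Product: 11 (1S,3R,5S,7S,8S)-8,10-dibromo-7,11,11-trimethyl-3-(prop-1-en-2-yl)-4,6-dioxatricyclo[5.4.0.0^1,5]undec-9-ene, via tribromo oxetane acetal 10 (not isolated)
Conditions: PPh3, DIAD, toluene, −20 to 0 °C; then DBU, 60 °C
Reagents that add atoms: none
Why: Proposed new method: the Mitsunobu betaine turns the lactol OH (the only acidic, unhindered hydroxyl; no β-hydrogen, so no enol ether can form) into an anomeric oxyphosphonium that ionises to the five-membered oxocarbenium ion, which the syn C7 tertiary hydroxyl, pressed against it by two quaternary carbons, captures irreversibly under non-acidic conditions (Ph3PO formation pays for the oxetane strain; the cis fusion fixes C5 as S), and DBU then removes HBr from the tertiary bromide away from oxygen to give the isopropenyl group; the closest known reaction types are the Mitsunobu cyclodehydration of β-hydroxy lactols to bicyclic oxetane acetals and the E2 dehydrobromination of 2-(2-bromopropan-2-yl) cyclic ethers.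

**Compound list**
1 | safranal (2,6,6-trimethylcyclohexa-1,3-diene-1-carbaldehyde) | CC1=C(C=O)C(C)(C)CC=C1 | starting material
2 | (±)-5-bromo-2,6,6-trimethylcyclohexa-1,3-diene-1-carbaldehyde (racemate) | CC1=C(C=O)C(C)(C)C(Br)C=C1 | intermediate
3 | prenyl bromide (1-bromo-3-methylbut-2-ene) | CC(C)=CCBr | starting material
4 | potassium (5-bromo-2,6,6-trimethylcyclohexa-2,4-dien-1-ylidene)methanolate (trienolate) | [K+].[O-]C=C1C(C)=CC=C(Br)C1(C)C | intermediate
5 | (±)-5-bromo-2,6,6-trimethyl-1-(3-methylbut-2-en-1-yl)cyclohexa-2,4-diene-1-carbaldehyde (racemate; only the 1R enantiomer goes on) | CC(C)=CCC1(C=O)C(C)=CC=C(Br)C1(C)C | intermediate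
6 | (1R)-5-bromo-1-{[(2R)-3,3-dimethyloxiran-2-yl]methyl}-2,6,6-trimethylcyclohexa-2,4-diene-1-carbaldehyde | CC1(C)O[C@@H]1C[C@@]2(C=O)C(C)=CC=C(Br)C2(C)C | intermediate
7 | (1S,2S,6R)-4-bromo-2-{[(2R)-3,3-dimethyloxiran-2-yl]methyl}-1,3,3-trimethyl-7-oxabicyclo[4.1.0]hept-4-ene-2-carbaldehyde | CC1(C)O[C@@H]1C[C@@]2(C=O)[C@]3(C)O[C@@H]3C=C(Br)C2(C)C | intermediate
8 | (1S,2S,3S)-3,5-dibromo-1-[(2R)-3-bromo-2-hydroxy-3-methylbutyl]-2-hydroxy-2,6,6-trimethylcyclohex-4-ene-1-carbaldehyde | CC(C)(Br)[C@H](O)C[C@@]1(C=O)[C@](C)(O)[C@@H](Br)C=C(Br)C1(C)C | intermediate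
9 | (3R,5S,6S,7S)-7,9-dibromo-3-(2-bromopropan-2-yl)-6,10,10-trimethyl-2-oxaspiro[4.5]dec-8-ene-1,6-diol (lactol, C1 epimers) | CC(C)(Br)[C@H]1C[C@@]2(C(O)O1)[C@](C)(O)[C@@H](Br)C=C(Br)C2(C)C | intermediate
10 | (1S,3R,5S,7S,8S)-8,10-dibromo-3-(2-bromopropan-2-yl)-7,11,11-trimethyl-4,6-dioxatricyclo[5.4.0.0^1,5]undec-9-ene | CC(C)(Br)[C@H]1C[C@@]23[C@@H](O1)O[C@]2(C)[C@@H](Br)C=C(Br)C3(C)C | intermediate
11 | (1S,3R,5S,7S,8S)-8,10-dibromo-7,11,11-trimethyl-3-(prop-1-en-2-yl)-4,6-dioxatricyclo[5.4.0.0^1,5]undec-9-ene (CNP0141320.1) | C=C(C)[C@H]1C[C@@]23[C@@H](O1)O[C@]2(C)[C@@H](Br)C=C(Br)C3(C)C | target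

**Step count and risks**
Total step count: 5. Longest linear sequence: 5 (from safranal 1).

Most likely to fail, first: step 2. C6 lies between two fully substituted carbons, so the trienolate may react at oxygen, at C8 or C10, or be formed by deprotonation of the C7 methyl group. The fallback sets out from 2 and comes back at 5. Condensation of 2 with cyclohexylamine (MgSO4, CH2Cl2) gives the N-cyclohexyl aldimine F1. LDA (THF, −78 °C) turns it into the lithiated azatriene (metalloenamine), which alkylates on carbon only with 3 to give the prenylated aldimine F2. Aqueous oxalic acid then releases 5.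

Second: step 3. Oxone may attack the formyl group, the mono-epoxide's aldehyde hydrate may open the side-chain oxirane, and the hindered ring alkene may react slowly or on the wrong face. The fallback sets out from 5 and comes back at 7. NaBH4 (MeOH, 0 °C) gives the neopentyl alcohol F3. The same Shi conditions, now without an aldehyde, epoxidise only the prenyl group to the epoxy alcohol F4. VO(acac)2/t-BuOOH (toluene, 0 °C) then delivers oxygen to C7=C8 from the face of the homoallylic CH2OH to give the bis-epoxy alcohol F5; the C6-epimeric series separates here as a diastereomer. Dess–Martin periodinane (NaHCO3, CH2Cl2) returns the aldehyde 7.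

Third: step 5. The oxocarbenium ion may be taken by the hydrazide anion before the strained oxetane closes. The fallback sets out from 6 (isolated, with its C6 epimer, by stopping step 3 after the faster side-chain epoxidation) and comes back at 10. MgBr2·OEt2 opens the side-chain oxirane at C3 and the C2 alkoxide lactolises to the diene lactol F6. NBS/NaHCO3 (MeCN, 0 °C) then makes the C7–O bond instead of the C5–O bond: the lactol oxygen adds 4-exo to C7 while bromine adds anti at C8, the way β,γ-unsaturated acids give bromo-β-lactones. The tether fixes C7 and C8 relative to C6 and gives 10 (its C6-epimeric series is removed as a diastereomer); DBU then finishes to 11 as in step 5.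

**Further compounds**
F1 | step 2 | N-cyclohexyl-1-(5-bromo-2,6,6-trimethylcyclohexa-1,3-dien-1-yl)methanimine | CC1=C(C=NC2CCCCC2)C(C)(C)C(Br)C=C1
F2 | step 2 | (±)-N-cyclohexyl-1-[5-bromo-2,6,6-trimethyl-1-(3-methylbut-2-en-1-yl)cyclohexa-2,4-dien-1-yl]methanimine | CC(C)=CCC1(C=NC2CCCCC2)C(C)=CC=C(Br)C1(C)C
F3 | step 3 | (±)-[5-bromo-2,6,6-trimethyl-1-(3-methylbut-2-en-1-yl)cyclohexa-2,4-dien-1-yl]methanol | CC(C)=CCC1(CO)C(C)=CC=C(Br)C1(C)C
F4 | step 3 | [(1R)-5-bromo-1-{[(2R)-3,3-dimethyloxiran-2-yl]methyl}-2,6,6-trimethylcyclohexa-2,4-dien-1-yl]methanol | CC1(C)O[C@@H]1C[C@@]2(CO)C(C)=CC=C(Br)C2(C)C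
F5 | step 3 | [(1S,2R,6R)-4-bromo-2-{[(2R)-3,3-dimethyloxiran-2-yl]methyl}-1,3,3-trimethyl-7-oxabicyclo[4.1.0]hept-4-en-2-yl]methanol | CC1(C)O[C@@H]1C[C@@]2(CO)[C@]3(C)O[C@@H]3C=C(Br)C2(C)C
F6 | step 5 | (3R,5R)-9-bromo-3-(2-bromopropan-2-yl)-6,10,10-trimethyl-2-oxaspiro[4.5]deca-6,8-dien-1-ol (C1 epimers) | CC(C)(Br)[C@H]1C[C@@]2(C(O)O1)C(C)=CC=C(Br)C2(C)C
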